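Numbering (pterocarpan): ring A = C1–C4, C4a, C11b. Ring B = O5, C6, C6a, C11a, C11b, C4a. Ring C = C6a, C6b, C10a, O11, C11a. Ring D = C6b–C10a with OMe on C9. Ring E = the dimethylpyran on C1(O)–C2.
Cuts, in order: O5–C6 (ring B), C6a–C11a (ring C), O11–C11a (benzyl aryl ether). Ring E is then cut from a phloroglucinaldehyde whose formyl carbon is C11a.
Enabling feature: C11a is a methine bound to O11 and benzylic to ring A (oxygen on C1, C3 and C4a), and it lies 1,5 to C6a. One oxidation level lower it is the CH2 of an O11 benzyl ether, the most hydridic C–H site that a carbenoid on C6a can reach.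
Forward: ring E is fused to ring A, and the A/E alcohol is joined through O11 to the ring D arylacetate. Diazo transfer and insertion close ring C, and ring B closes last at the achiral C6.
Stereochemistry: C6a and C11a are both set in the insertion by a chiral dirhodium carboxylate (kinetic cis). C6a leaves the ester level before any base is met, and no later step touches either centre.

Key step: step 9

Assumption: simple [2-(benzyloxy)phenyl]diazoacetates are taken to give the (2R,3S) ester with the (S)-tert-leucinate catalyst, and the same sense of induction is taken to hold here. The (R)-ligand catalyst is therefore used, and the configuration of the insertion product is to be verified before the endgame.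

Step 1
Reactants: 1 2,4,6-trihydroxybenzaldehyde
Product: 2 4-(benzyloxy)-2,6-dihydroxybenzaldehyde
Conditions: BnBr (1.0 equiv), NaHCO3, DMF, 40 °C
Reagents that add atoms: benzyl bromide, BrCc1ccccc1
Why: Regioselective Williamson etherification: the C4 hydroxyl is the most acidic and least hindered one and takes no part in the hydrogen bond to the formyl oxygen, so one equivalent of halide with a weak base in a dipolar aprotic solvent (which also favours O- over C-benzylation) should give mainly the symmetrical 4-O-benzyl ether, whose only task is to block the para oxygen during the pyran annulation.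

Step 2
Reactants: 2 4-(benzyloxy)-2,6-dihydroxybenzaldehyde, 3 3-methylbut-2-enal (prenal)
Product: 5 5-(benzyloxy)-7-hydroxy-2,2-dimethyl-2H-chromene-8-carbaldehyde, via ortho-quinone methide 4 (not isolated)
Conditions: 3 (1.2 equiv), Ca(OH)2, MeOH, rt
Reagents that add atoms: none
Why: Base-mediated formal [3+3] chromene annulation of an acylresorcinol with an enal (ortho C-alkylation of the calcium phenoxide, loss of water to the ortho-quinone methide and oxa-6π electrocyclisation); C3 and C5 of 2 are equivalent and, with O4 benzylated, only a hydroxyl next to the formyl group flanks the new carbon substituent, so the pyran oxygen can end up only on the future C1.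

Step 3
Reactants: 5 5-(benzyloxy)-7-hydroxy-2,2-dimethyl-2H-chromene-8-carbaldehyde
Product: 6 5,7-dihydroxy-2,2-dimethylchroman-8-carbaldehyde
Conditions: H2 (1 atm), Pd/C (10 %), EtOAc–MeOH, rt
Reagents that add atoms: none
Why: Heterogeneous catalytic hydrogenation saturates the chromene double bond and hydrogenolyses the benzyl ether in one operation, while the chelated and strongly donor-substituted aldehyde should be reduced much more slowly at one atmosphere in a neutral solvent.

Step 4
Reactants: 6 5,7-dihydroxy-2,2-dimethylchroman-8-carbaldehyde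
Product: 7 5,7-bis[(tert-butyldimethylsilyl)oxy]-2,2-dimethylchroman-8-carbaldehyde
Conditions: TBSCl (2.5 equiv), imidazole, DMF, rt → 40 °C
Reagents that add atoms: tert-butyldimethylsilyl chloride, CC(C)(C)[Si](C)(C)Cl
Why: Standard silylation of phenols with a silyl chloride and imidazole; silyl ethers are weaker donors than alkyl ethers, offer the carbenoid no C–H bond next to oxygen, and leave with fluoride, so that the finished pterocarpan, whose C11a–O11 bond is itself benzylic, never has to face hydrogenolysis.

Step 5
Reactants: 7 5,7-bis[(tert-butyldimethylsilyl)oxy]-2,2-dimethylchroman-8-carbaldehyde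
Product: 8 {5,7-bis[(tert-butyldimethylsilyl)oxy]-2,2-dimethylchroman-8-yl}methanol
Conditions: iBu2AlH (1.1 equiv), CH2Cl2, −78 °C; aq. potassium sodium tartrate
Reagents that add atoms: none
Why: Hydride reduction of an aldehyde; the covalent aluminium alkoxide formed at −78 °C should not set off the silyl shift from O5 to the new oxygen that a free alkoxide could, and the neutral tartrate work-up spares the acid-labile trioxygenated benzyl alcohol.

Step 6
Reactants: 9 (2-hydroxy-4-methoxyphenyl)acetic acid
Product: 10 methyl (2-hydroxy-4-methoxyphenyl)acetate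
Conditions: MeOH, H2SO4 (cat.), reflux
Reagents that add atoms: methanol, CO
Why: Fischer esterification, in which the large excess of methanol holds the product as the open hydroxy ester and not as the benzofuranone lactone.

Step 7
Reactants: 8 {5,7-bis[(tert-butyldimethylsilyl)oxy]-2,2-dimethylchroman-8-yl}methanol, 10 methyl (2-hydroxy-4-methoxyphenyl)acetate
Product: 11 methyl [2-({5,7-bis[(tert-butyldimethylsilyl)oxy]-2,2-dimethylchroman-8-yl}methoxy)-4-methoxyphenyl]acetate
Conditions: PPh3, DIAD, toluene, 0 °C → rt
Reagents that add atoms: none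
Why: Mitsunobu etherification of a primary benzylic alcohol with a phenol forms O11–C11a under neutral conditions and avoids the unstable trioxygenated benzyl halide, and the non-polar solvent keeps the oxyphosphonium phenoxide ion pair tight so that attack through oxygen should prevail.

Step 8
Reactants: 11 methyl [2-({5,7-bis[(tert-butyldimethylsilyl)oxy]-2,2-dimethylchroman-8-yl}methoxy)-4-methoxyphenyl]acetate
Product: 12 methyl diazo[2-({5,7-bis[(tert-butyldimethylsilyl)oxy]-2,2-dimethylchroman-8-yl}methoxy)-4-methoxyphenyl]acetate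
Conditions: p-ABSA, DBU, dry MeCN, 0 °C → rt
Reagents that add atoms: 4-acetamidobenzenesulfonyl azide (p-ABSA), CC(=O)Nc1ccc(cc1)S(=O)(=O)N=[N+]=[N-]
Why: Regitz diazo transfer from a sulfonyl azide to the amidine-generated ester enolate is the standard entry to aryldiazoacetates, and strict exclusion of water keeps the base from cleaving the aryl silyl ethers.

Step 9
Reactants: 12 methyl diazo[2-({5,7-bis[(tert-butyldimethylsilyl)oxy]-2,2-dimethylchroman-8-yl}methoxy)-4-methoxyphenyl]acetate
Product: 13 methyl (2S,3R)-2-{5,7-bis[(tert-butyldimethylsilyl)oxy]-2,2-dimethylchroman-8-yl}-6-methoxy-2,3-dihydro-1-benzofuran-3-carboxylate (aryl and ester cis)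
Conditions: Rh2(R-PTTL)4 {dirhodium tetrakis[N-phthaloyl-(R)-tert-leucinate]} (2 mol %), 4 Å molecular sieves, toluene, −78 → −40 °C
Reagents that add atoms: none
Why: The divalent rhodium dimer expels N2 from 12, and the resulting donor/acceptor carbenoid at C6a takes up a C11a hydrogen and bonds to C11a in one concerted but asynchronous three-centre event. The closest known reaction type is the enantioselective intramolecular C–H insertion of methyl [2-(benzyloxy)phenyl]diazoacetates with N-phthaloyl amino acid dirhodium carboxylates, which gives cis-2-aryl-2,3-dihydrobenzofuran-3-carboxylates. Ring C (C6a, C6b, C10a, O11, C11a) closes as a five-membered ring by 1,5-insertion. C11a is set by the choice that the chiral ligand pocket makes between the two enantiotopic benzylic hydrogens (insertion with retention) and C6a by the carbenoid face that the same pocket leaves open, the kinetic transition state placing ring A and the ester cis. The step needs site selectivity over the methoxy, silyl methyl and chroman C–H bonds and over attack on ring A itself; O11 and the oxygens on C1, C3 and C4a stabilise the partial positive charge at C11a, every other C–H bond would need a larger ring, and both ortho positions of ring A are blocked. Low temperature, a non-polar solvent and silyl in place of alkyl ethers on ring A are chosen to keep the hydrogen transfer concerted, and the ester meets no base before step 10.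

Step 10
Reactants: 13 methyl (2S,3R)-2-{5,7-bis[(tert-butyldimethylsilyl)oxy]-2,2-dimethylchroman-8-yl}-6-methoxy-2,3-dihydro-1-benzofuran-3-carboxylate
Product: 14 [(2S,3S)-2-{5,7-bis[(tert-butyldimethylsilyl)oxy]-2,2-dimethylchroman-8-yl}-6-methoxy-2,3-dihydro-1-benzofuran-3-yl]methanol
Conditions: iBu2AlH (3 equiv), CH2Cl2, −78 → −20 °C; aq. potassium sodium tartrate
Reagents that add atoms: none
Why: Reduction of the ester to the primary alcohol with a non-basic aluminium hydride takes C6 to the level needed for ring B without enolising the ester, so the kinetic cis relationship is kept and C6a is no longer acidic afterwards.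

Step 11
Reactants: 14 [(2S,3S)-2-{5,7-bis[(tert-butyldimethylsilyl)oxy]-2,2-dimethylchroman-8-yl}-6-methoxy-2,3-dihydro-1-benzofuran-3-yl]methanol
Product: 15 8-[(2S,3S)-3-(hydroxymethyl)-6-methoxy-2,3-dihydro-1-benzofuran-2-yl]-2,2-dimethylchroman-5,7-diol
Conditions: Bu4NF, AcOH (2.5 equiv each), THF, 0 °C
Reagents that add atoms: none
Why: Fluoride cleavage of both aryl silyl ethers, buffered with acetic acid so that phenols and not phenoxides are released, which should hold back opening of ring C to a quinone methide and thus keep C11a intact.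

Step 12
Reactants: 15 8-[(2S,3S)-3-(hydroxymethyl)-6-methoxy-2,3-dihydro-1-benzofuran-2-yl]-2,2-dimethylchroman-5,7-diol
Product: 16 (6aS,11aS)-3-hydroxy-9-methoxypterocarpan with a 2,2-dimethyl-3,4-dihydro-2H-pyran ring fused at C1–C2, pyran oxygen on C1 (CNP0207547.1)
Conditions: PPh3, DIAD, THF (0.01 M), 0 °C → rt
Reagents that add atoms: none
Why: Intramolecular Mitsunobu etherification (6-exo-tet) closes ring B: only the primary C6 hydroxyl is activated, only O5 can reach it within the molecule, the C3 hydroxyl could react only between molecules and is outrun at high dilution, and since no bond at C6a or C11a is touched the cis (6aS,11aS) fusion is carried over.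

Compound list
1 | 2,4,6-trihydroxybenzaldehyde | O=Cc1c(O)cc(O)cc1O | starting material
2 | 4-(benzyloxy)-2,6-dihydroxybenzaldehyde | O=Cc1c(O)cc(OCc2ccccc2)cc1O | intermediate
3 | 3-methylbut-2-enal (prenal) | CC(C)=CC=O | starting material
4 | 4-(benzyloxy)-2-hydroxy-5-(3-methylbut-2-enylidene)-6-oxocyclohexa-1,3-diene-1-carbaldehyde (ortho-quinone methide, not isolated) | O=CC1=C(O)C=C(OCc2ccccc2)C(=CC=C(C)C)C1=O | intermediate
5 | 5-(benzyloxy)-7-hydroxy-2,2-dimethyl-2H-chromene-8-carbaldehyde | O=Cc1c(O)cc(OCc2ccccc2)c2C=CC(C)(C)Oc12 | intermediate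
6 | 5,7-dihydroxy-2,2-dimethylchroman-8-carbaldehyde | O=Cc1c(O)cc(O)c2CCC(C)(C)Oc12 | intermediate
7 | 5,7-bis[(tert-butyldimethylsilyl)oxy]-2,2-dimethylchroman-8-carbaldehyde | O=Cc1c(O[Si](C)(C)C(C)(C)C)cc(O[Si](C)(C)C(C)(C)C)c2CCC(C)(C)Oc12 | intermediate
8 | {5,7-bis[(tert-butyldimethylsilyl)oxy]-2,2-dimethylchroman-8-yl}methanol | OCc1c(O[Si](C)(C)C(C)(C)C)cc(O[Si](C)(C)C(C)(C)C)c2CCC(C)(C)Oc12 | intermediate
9 | (2-hydroxy-4-methoxyphenyl)acetic acid | COc1ccc(CC(=O)O)c(O)c1 | starting material
10 | methyl (2-hydroxy-4-methoxyphenyl)acetate | COC(=O)Cc1ccc(OC)cc1O | intermediate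
11 | methyl [2-({5,7-bis[(tert-butyldimethylsilyl)oxy]-2,2-dimethylchroman-8-yl}methoxy)-4-methoxyphenyl]acetate | COC(=O)Cc1ccc(OC)cc1OCc1c(O[Si](C)(C)C(C)(C)C)cc(O[Si](C)(C)C(C)(C)C)c2CCC(C)(C)Oc12 | intermediate
12 | methyl diazo[2-({5,7-bis[(tert-butyldimethylsilyl)oxy]-2,2-dimethylchroman-8-yl}methoxy)-4-methoxyphenyl]acetate | COC(=O)C(=[N+]=[N-])c1ccc(OC)cc1OCc1c(O[Si](C)(C)C(C)(C)C)cc(O[Si](C)(C)C(C)(C)C)c2CCC(C)(C)Oc12 | intermediate
13 | methyl (2S,3R)-2-{5,7-bis[(tert-butyldimethylsilyl)oxy]-2,2-dimethylchroman-8-yl}-6-methoxy-2,3-dihydro-1-benzofuran-3-carboxylate | COc1ccc2c(c1)O[C@H](c1c(O[Si](C)(C)C(C)(C)C)cc(O[Si](C)(C)C(C)(C)C)c3CCC(C)(C)Oc13)[C@@H]2C(=O)OC | intermediate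
14 | [(2S,3S)-2-{5,7-bis[(tert-butyldimethylsilyl)oxy]-2,2-dimethylchroman-8-yl}-6-methoxy-2,3-dihydro-1-benzofuran-3-yl]methanol | COc1ccc2c(c1)O[C@H](c1c(O[Si](C)(C)C(C)(C)C)cc(O[Si](C)(C)C(C)(C)C)c3CCC(C)(C)Oc13)[C@@H]2CO | intermediate
15 | 8-[(2S,3S)-3-(hydroxymethyl)-6-methoxy-2,3-dihydro-1-benzofuran-2-yl]-2,2-dimethylchroman-5,7-diol | COc1ccc2c(c1)O[C@H](c1c(O)cc(O)c3CCC(C)(C)Oc13)[C@@H]2CO | intermediate
16 | (6aS,11aS)-3-hydroxy-9-methoxypterocarpan with a 2,2-dimethyl-3,4-dihydro-2H-pyran ring fused at C1–C2, pyran oxygen on C1 (CNP0207547.1) | COc1ccc2c(c1)O[C@@H]1c3c(cc(O)c4c3OC(C)(C)CC4)OC[C@H]21 | target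

Total step count: 12. Longest linear sequence: 11 steps (steps 1–5 and 7–12). Step 6 is the one-step side branch.

**Steps most likely to fail**

**Step 9 is most at risk.** Ring A carries three oxygen donors, so the hydrogen transfer may turn into a full hydride shift. The two ortho substituents also crowd the cis transition state. Ion-pair collapse would then erode the cis relationship and the enantioselectivity, or the ether would fragment.

The fallback changes the substrate and not the catalyst. It sets out from 6 and comes back at 15, and it caps the donor para to C11a with an acyl group.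
- Pivaloyl chloride and Et3N (CH2Cl2, 0 °C) should acylate only the non-chelated C5 hydroxyl of 6, giving 8-formyl-7-hydroxy-2,2-dimethylchroman-5-yl pivalate F1.
- TBSCl and imidazole then give the 7-O-silyl aldehyde F2.
- One equivalent of iBu2AlH at −78 °C, where the hindered pivalate is left alone, gives the benzyl alcohol F3.
- Mitsunobu coupling with 10 gives the benzyl aryl ether F4.
- Diazo transfer gives the diazo ester F5.
- The same rhodium catalyst gives the cis dihydrobenzofuran ester F6.
- Excess iBu2AlH reduces the methyl ester and removes the pivalate in one operation, giving the phenol alcohol F7.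
- Buffered Bu4NF frees O5 to give 15.

**Step 11 comes second.** Once O5 and the C3 oxygen are free, ring C may open to an ortho- or para-quinone methide and close again. That would epimerise C11a towards the more stable trans isomer while ring B is still open.

The fallback never lets the free phenol wait. It sets out from 14 and comes back at 16, so that 15 and step 12 are bypassed.
- MsCl and Et3N (CH2Cl2, −20 °C) convert 14 into the primary methanesulfonate F8.
- Bu4NF in dilute THF at 0 °C then strips both silyl groups.
- The O5 phenoxide should displace the sulfonate (6-exo-tet, SN2 at the achiral C6) as soon as it is released.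
- In the closed tetracycle, any reversible opening at C11a can only return the cis fusion.

**Step 7 comes third.** The oxyphosphonium salt of the crowded, very electron-rich alcohol 8 may ionise. C-benzylation of the phenol or self-condensation would then take the place of ether formation.

The fallback replaces the redox condensation by a palladium-catalysed benzylic substitution of the Tsuji–Trost type. It sets out from 8 and comes back at 11.
- Methyl chloroformate and pyridine give the benzyl methyl carbonate F9.
- With Pd(η3-C3H5)(C5H5) and DPEphos in toluene at 60–80 °C, zerovalent palladium should ionise the carbonate to an η3-benzyl complex with loss of CO2.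
- The methoxide released deprotonates 10, and the phenoxide attacks the benzyl ligand through oxygen under neutral conditions to give 11.

Further compounds
F1 | step 9 | 8-formyl-7-hydroxy-2,2-dimethylchroman-5-yl pivalate | O=Cc1c(O)cc(OC(=O)C(C)(C)C)c2CCC(C)(C)Oc12
F2 | step 9 | 7-[(tert-butyldimethylsilyl)oxy]-8-formyl-2,2-dimethylchroman-5-yl pivalate | O=Cc1c(O[Si](C)(C)C(C)(C)C)cc(OC(=O)C(C)(C)C)c2CCC(C)(C)Oc12
F3 | step 9 | 7-[(tert-butyldimethylsilyl)oxy]-8-(hydroxymethyl)-2,2-dimethylchroman-5-yl pivalate | OCc1c(O[Si](C)(C)C(C)(C)C)cc(OC(=O)C(C)(C)C)c2CCC(C)(C)Oc12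
F4 | step 9 | 7-[(tert-butyldimethylsilyl)oxy]-8-{[5-methoxy-2-(2-methoxy-2-oxoethyl)phenoxy]methyl}-2,2-dimethylchroman-5-yl pivalate | COC(=O)Cc1ccc(OC)cc1OCc1c(O[Si](C)(C)C(C)(C)C)cc(OC(=O)C(C)(C)C)c2CCC(C)(C)Oc12
F5 | step 9 | 7-[(tert-butyldimethylsilyl)oxy]-8-{[2-(1-diazo-2-methoxy-2-oxoethyl)-5-methoxyphenoxy]methyl}-2,2-dimethylchroman-5-yl pivalate | COC(=O)C(=[N+]=[N-])c1ccc(OC)cc1OCc1c(O[Si](C)(C)C(C)(C)C)cc(OC(=O)C(C)(C)C)c2CCC(C)(C)Oc12
F6 | step 9 | methyl (2S,3R)-2-{7-[(tert-butyldimethylsilyl)oxy]-2,2-dimethyl-5-(pivaloyloxy)chroman-8-yl}-6-methoxy-2,3-dihydro-1-benzofuran-3-carboxylate | COc1ccc2c(c1)O[C@H](c1c(O[Si](C)(C)C(C)(C)C)cc(OC(=O)C(C)(C)C)c3CCC(C)(C)Oc13)[C@@H]2C(=O)OC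
F7 | step 9 | 7-[(tert-butyldimethylsilyl)oxy]-8-[(2S,3S)-3-(hydroxymethyl)-6-methoxy-2,3-dihydro-1-benzofuran-2-yl]-2,2-dimethylchroman-5-ol | COc1ccc2c(c1)O[C@H](c1c(O[Si](C)(C)C(C)(C)C)cc(O)c3CCC(C)(C)Oc13)[C@@H]2CO
F8 | step 11 | [(2S,3S)-2-{5,7-bis[(tert-butyldimethylsilyl)oxy]-2,2-dimethylchroman-8-yl}-6-methoxy-2,3-dihydro-1-benzofuran-3-yl]methyl methanesulfonate | COc1ccc2c(c1)O[C@H](c1c(O[Si](C)(C)C(C)(C)C)cc(O[Si](C)(C)C(C)(C)C)c3CCC(C)(C)Oc13)[C@@H]2COS(C)(=O)=O
F9 | step 7 | {5,7-bis[(tert-butyldimethylsilyl)oxy]-2,2-dimethylchroman-8-yl}methyl methyl carbonate | COC(=O)OCc1c(O[Si](C)(C)C(C)(C)C)cc(O[Si](C)(C)C(C)(C)C)c2CCC(C)(C)Oc12
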